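**Retrosynthetic overview**
1. Feature addressed: C2 of ring C is a benzylic ether carbon that lies β to C4=O and is conjugated through ring B to the 4′-OH. It therefore racemises via ring-opened chalcone or quinone methide forms. The usual 3′-alkylchalcone precursor can also close through either ortho-OH, giving the 6- or the 8-alkyl flavanone.
2. Key disconnection, C2–C1′: ring B is added as an arylboronic acid across C2=C3 of an intact, achiral 6-alkylated chromone by Rh/chiral diene 1,4-addition. This sets (2S) in the next-to-last step, and no chalcone is ever formed.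
3. Second disconnection, C6–C1″: a C6 arylzinc is coupled under Pd(0) with an (E)-allylic acetate, keeping the C2″=C3″ geometry. The arylzinc comes from an iodide placed ortho to the chelated 5-OH.
4. The C7″ tertiary alcohol comes from site-selective Markovnikov hydration of the distal alkene of geranyl acetate.
5. Ring order: rings A and C are bought fused (5,7-dihydroxychromone), ring B is attached last, and no ring is closed in the route. Four aryl silyl ethers are removed at the end with weakly acidic fluoride.

Key step: step 8

Assumption: the (S,S)-diene/Rh catalyst is taken to deliver the aryl group to the face of C2 that gives (2S), by analogy with cyclic enones. The antipodal ligand is equally accessible if the assay of 15 shows the opposite sense. Compounds 1, 5 and 10 are catalogue compounds.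

**Step 1**
Reactants: 1 5,7-dihydroxychromone
Product: 2 7-(tert-butyldimethylsilyloxy)-5-hydroxychromone
Conditions: TBSCl (1.05 equiv), imidazole, DMF, 0 °C to rt
Reagents that add atoms: tert-butyldimethylsilyl chloride, CC(C)(C)[Si](C)(C)Cl
Why: Silyl ether formation should stop at O7, because the 7-OH is the acidic, free phenol while the 5-OH is held in a hydrogen bond to C4=O.

**Step 2**
Reactants: 2 7-(tert-butyldimethylsilyloxy)-5-hydroxychromone
Product: 3 7-(tert-butyldimethylsilyloxy)-5-hydroxy-6-iodochromone
Conditions: NIS (1.05 equiv), DMF, 0 °C to rt, dark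
Reagents that add atoms: N-iodosuccinimide, O=C1CCC(=O)N1I
Why: Electrophilic aromatic iodination should go ortho to the only free, chelated phenol (C6), as is known for 5-hydroxy-7-alkoxyflavones and 2-hydroxy-4,6-dialkoxyacetophenones.

**Step 3**
Reactants: 3 7-(tert-butyldimethylsilyloxy)-5-hydroxy-6-iodochromone
Product: 4 5,7-bis(tert-butyldimethylsilyloxy)-6-iodochromone
Conditions: TBSOTf (1.3 equiv), 2,6-lutidine, CH2Cl2, 0 °C to rt
Reagents that add atoms: tert-butyldimethylsilyl triflate, CC(C)(C)[Si](C)(C)OS(=O)(=O)C(F)(F)F
Why: The silyl triflate is reactive enough to silylate the chelated, hindered 5-OH, and any reversible O-silylation of the pyranone carbonyl is undone on aqueous work-up.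

**Step 4**
Reactants: 5 geranyl acetate
Product: 7 (2E)-7-hydroxy-3,7-dimethyloct-2-en-1-yl acetate, via organomercurial acetate 6 (not isolated)
Conditions: Hg(OAc)2 (1.0 equiv), THF/H2O, rt; then NaBH4, aq NaOH, 0 °C, short contact
Reagents that add atoms: water, O
Why: Oxymercuration–demercuration gives Markovnikov hydration of the electron-rich C6=C7 alkene in preference to the C2=C3 alkene, which the allylic acetate deactivates; the mercurated carbon of 6 loses its stereocentre on reduction, and the (E)-alkene is untouched.

**Step 5**
Reactants: 4 5,7-bis(tert-butyldimethylsilyloxy)-6-iodochromone; 7 (2E)-7-hydroxy-3,7-dimethyloct-2-en-1-yl acetate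
Product: 9 5,7-bis(tert-butyldimethylsilyloxy)-6-[(2E)-7-hydroxy-3,7-dimethyloct-2-en-1-yl]chromone, via arylzinc iodide 8 (not isolated)
Conditions: Zn dust (activated), LiCl, THF, 40 °C; then 7 (1.2 equiv), Pd(PPh3)4 (5 mol %), THF, rt to 40 °C
Reagents that add atoms: none
Why: LiCl-promoted zinc insertion into C6–I tolerates the chromone, and the Negishi-type coupling with the π-allylpalladium species from 7 forms the bond at the unsubstituted allyl terminus faster than syn/anti exchange at the fully substituted terminus, so the linear (E)-product should result; arylzinc halides are protonated only slowly by a tertiary alcohol.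

**Step 6**
Reactants: 10 4-bromocatechol
Product: 11 4-bromo-1,2-bis(tert-butyldimethylsilyloxy)benzene
Conditions: TBSCl (2.3 equiv), imidazole, DMF, rt
Reagents that add atoms: tert-butyldimethylsilyl chloride, CC(C)(C)[Si](C)(C)Cl
Why: Standard silyl ether formation on both catechol hydroxyls masks the chelating, oxidisable diol.

**Step 7**
Reactants: 11 4-bromo-1,2-bis(tert-butyldimethylsilyloxy)benzene
Product: 14 3,4-bis(tert-butyldimethylsilyloxy)phenylboronic acid, via aryllithium 12 (not isolated), via lithium triisopropoxyborate 13 (not isolated)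
Conditions: n-BuLi, THF, −78 °C; B(OiPr)3, −78 °C to rt; 1 M HCl to pH 5–6
Reagents that add atoms: triisopropyl borate, CC(C)OB(OC(C)C)OC(C)C; water, O
Why: Bromine–lithium exchange followed by borate trapping and hydrolysis is the standard boronic acid synthesis, and the lithiated carbon has no ortho silyloxy group, so no silyl migration is expected.

**Step 8**
Reactants: 9 5,7-bis(tert-butyldimethylsilyloxy)-6-[(2E)-7-hydroxy-3,7-dimethyloct-2-en-1-yl]chromone; 14 3,4-bis(tert-butyldimethylsilyloxy)phenylboronic acid
Product: 15 (2S)-5,7-bis(tert-butyldimethylsilyloxy)-2-[3,4-bis(tert-butyldimethylsilyloxy)phenyl]-6-[(2E)-7-hydroxy-3,7-dimethyloct-2-en-1-yl]chroman-4-one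
Conditions: 14 (2 equiv), [RhCl(C2H4)2]2 (2.5 mol %), (1S,4S)-2,5-diphenylbicyclo[2.2.2]octa-2,5-diene (5.5 mol %), aq KOH (10 mol %), toluene/H2O 10:1, 35 °C
Reagents that add atoms: none
Why: Hayashi–Miyaura reaction: the aryl group of 14 is transmetalated to a hydroxorhodium(I)–diene complex, C2=C3 of 9 binds to the aryl–rhodium species, migratory insertion places the aryl group on C2, and water protonates the oxa-π-allyl rhodium enolate at C3 and regenerates Rh–OH. The closest known reaction type is the rhodium/chiral diene (or electron-poor bisphosphine) catalysed 1,4-addition of arylboronic acids to 4H-chromen-4-ones, an established enantioselective entry to flavanones, including ones with oxygenated A rings. No ring is closed: rings A and C are already in place, so the 6- versus 8-alkyl ambiguity of a chalcone closure cannot arise, and the step joins ring B through the C2–C1′ bond. The single new stereocentre C2 is controlled by the C2-symmetric diene, whose phenyl groups let the flat chromone bind with only one face of C2=C3 toward the aryl–rhodium bond, which should give (2S) with the (S,S) ligand. The step needs 1,4- over 1,2-addition, enolate protonation faster than β-aryloxide elimination (opening of ring C), and no reaction at C2″=C3″ or the tertiary alcohol; the 5-OTBS group shields C4=O, the aqueous and nearly base-free medium at mild temperature favours protonation, an unactivated trisubstituted alkene does not insert into aryl–rhodium, and a free alcohol is harmless in a reaction run in water. Because this step is next to last, the labile C2 centre afterwards meets only a weakly acidic fluoride step.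

**Step 9**
Reactants: 15 (2S)-tetrasilylated flavanone
Product: 16 prokinawan
Conditions: KHF2 (excess), MeOH/THF, rt, argon
Reagents that add atoms: none
Why: Fluoride-induced cleavage of phenolic silyl ethers in a bifluoride-buffered, weakly acidic medium should free all four phenols without generating the 4′-phenoxide or C3 enolate that racemise C2; the medium is also too weakly acidic to protonate the alkene or ionise the tertiary alcohol.

**Compound list**
1 | 5,7-dihydroxychromone | O=c1ccoc2cc(O)cc(O)c12 | starting material
2 | 7-(tert-butyldimethylsilyloxy)-5-hydroxychromone | O=c1ccoc2cc(O[Si](C)(C)C(C)(C)C)cc(O)c12 | intermediate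
3 | 7-(tert-butyldimethylsilyloxy)-5-hydroxy-6-iodochromone | Ic1c(O[Si](C)(C)C(C)(C)C)cc2occc(=O)c2c1O | intermediate
4 | 5,7-bis(tert-butyldimethylsilyloxy)-6-iodochromone | Ic1c(O[Si](C)(C)C(C)(C)C)cc2occc(=O)c2c1O[Si](C)(C)C(C)(C)C | intermediate
5 | geranyl acetate | CC(C)=CCC/C(C)=C/COC(C)=O | starting material
6 | (2E)-6-(acetoxymercurio)-7-hydroxy-3,7-dimethyloct-2-en-1-yl acetate (racemic at C6) | CC(=O)OC/C=C(\C)CCC([Hg]OC(C)=O)C(C)(C)O | intermediate
7 | (2E)-7-hydroxy-3,7-dimethyloct-2-en-1-yl acetate | CC(=O)OC/C=C(\C)CCCC(C)(C)O | intermediate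
8 | [5,7-bis(tert-butyldimethylsilyloxy)-4-oxochromen-6-yl]zinc iodide | I[Zn]c1c(O[Si](C)(C)C(C)(C)C)cc2occc(=O)c2c1O[Si](C)(C)C(C)(C)C | intermediate
9 | 5,7-bis(tert-butyldimethylsilyloxy)-6-[(2E)-7-hydroxy-3,7-dimethyloct-2-en-1-yl]chromone | C/C(=C\Cc1c(O[Si](C)(C)C(C)(C)C)cc2occc(=O)c2c1O[Si](C)(C)C(C)(C)C)CCCC(C)(C)O | intermediate
10 | 4-bromocatechol | Oc1ccc(Br)cc1O | starting material
11 | 4-bromo-1,2-bis(tert-butyldimethylsilyloxy)benzene | CC(C)(C)[Si](C)(C)Oc1ccc(Br)cc1O[Si](C)(C)C(C)(C)C | intermediate
12 | 3,4-bis(tert-butyldimethylsilyloxy)phenyllithium | [Li]c1ccc(O[Si](C)(C)C(C)(C)C)c(O[Si](C)(C)C(C)(C)C)c1 | intermediate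
13 | lithium [3,4-bis(tert-butyldimethylsilyloxy)phenyl]triisopropoxyborate | [Li+].CC(C)O[B-](OC(C)C)(OC(C)C)c1ccc(O[Si](C)(C)C(C)(C)C)c(O[Si](C)(C)C(C)(C)C)c1 | intermediate
14 | 3,4-bis(tert-butyldimethylsilyloxy)phenylboronic acid | OB(O)c1ccc(O[Si](C)(C)C(C)(C)C)c(O[Si](C)(C)C(C)(C)C)c1 | intermediate
15 | (2S)-5,7-bis(tert-butyldimethylsilyloxy)-2-[3,4-bis(tert-butyldimethylsilyloxy)phenyl]-6-[(2E)-7-hydroxy-3,7-dimethyloct-2-en-1-yl]chroman-4-one | C/C(=C\Cc1c(O[Si](C)(C)C(C)(C)C)cc2c(c1O[Si](C)(C)C(C)(C)C)C(=O)C[C@@H](c1ccc(O[Si](C)(C)C(C)(C)C)c(O[Si](C)(C)C(C)(C)C)c1)O2)CCCC(C)(C)O | intermediate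
16 | prokinawan, (2S)-2-(3,4-dihydroxyphenyl)-5,7-dihydroxy-6-[(2E)-7-hydroxy-3,7-dimethyloct-2-en-1-yl]chroman-4-one | C/C(=C\Cc1c(O)cc2c(c1O)C(=O)C[C@@H](c1ccc(O)c(O)c1)O2)CCCC(C)(C)O | target

**Total step count:** 9
**Longest linear sequence:** 6 steps (1 → 2 → 3 → 4 → 9 → 15 → 16)

**Steps most likely to fail**

**Step 8.** Three things may go wrong:
- Insertion may be slow, because the 5,7-dioxygenated chromone is a weak acceptor.
- β-Aryloxide elimination from the rhodium enolate may open ring C and erode the enantiomeric purity through unselective reclosure.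
- Facial discrimination may be insufficient.

The fallback sets out from 9 and 14 and returns at 15. It replaces asymmetric induction by resolution. The C2–C1′ bond is made with the more active achiral catalyst [Rh(OH)(cod)]2 in dioxane/water, which should give the racemic tetrasilylated flavanone F1. F1 is then subjected to kinetic resolution by Noyori–Ikariya transfer hydrogenation (Rh or Ru–TsDPEN, HCO2H/Et3N), a known way to resolve flavanones. The catalyst antipode is chosen so that the (2R)-ketone is reduced faster, to the cis-(2R,4R)-flavan-4-ol F2. The unreacted (2S)-ketone is 15 and is separated from F2 by chromatography.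

**Step 5.** Three things may go wrong:
- Zinc insertion or transmetalation may be sluggish at a carbon flanked by two silyloxy groups.
- The arylzinc may be protonated by the tertiary alcohol.
- Alkene geometry may be partly lost through π–σ–π exchange.

The fallback sets out from 4 and returns at 9. It reverses the roles of the partners. Commercial myrcenol F3 already carries the C7″ alcohol. It is treated with pinacolborane (2 equiv, the first capping the alcohol) under iron/iminopyridine-catalysed 1,4-hydroboration of the 2-substituted diene, which should give the (E)-allylboronate O-borate F4. An α-selective Suzuki–Miyaura coupling of F4 with iodide 4 follows (Pd with a bulky dialkylbiarylphosphine or NHC ligand, aq K3PO4, THF). The O–B bond hydrolyses in the aqueous base, and 9 should be obtained. Any (Z)-isomer would be removed on silver nitrate-impregnated silica.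

**Step 2.** Iodination at C8 may compete, or double iodination may occur. The fallback sets out from 1 and returns at 4. It decides the regiochemistry by selective removal of iodine instead of selective introduction. Exhaustive iodination (NIS, 2.2 equiv) should give 5,7-dihydroxy-6,8-diiodochromone F5. Silylation of both phenols (TBSOTf, 2,6-lutidine) should give the bis-silyl diiodide F6. Pd(PPh3)4-catalysed hydrodeiodination with one equivalent of Bu3SnH should then take place at C8. That position is flanked by only one silyl ether and is the more accessible site for oxidative addition, so 4 is left.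

**Further compounds**
F1 | step 8 | racemic 5,7-bis(tert-butyldimethylsilyloxy)-2-[3,4-bis(tert-butyldimethylsilyloxy)phenyl]-6-[(2E)-7-hydroxy-3,7-dimethyloct-2-en-1-yl]chroman-4-one | C/C(=C\Cc1c(O[Si](C)(C)C(C)(C)C)cc2c(c1O[Si](C)(C)C(C)(C)C)C(=O)CC(c1ccc(O[Si](C)(C)C(C)(C)C)c(O[Si](C)(C)C(C)(C)C)c1)O2)CCCC(C)(C)O
F2 | step 8 | cis-(2R,4R)-flavan-4-ol derived from the (2R)-enantiomer of F1 | C/C(=C\Cc1c(O[Si](C)(C)C(C)(C)C)cc2c(c1O[Si](C)(C)C(C)(C)C)[C@H](O)C[C@H](c1ccc(O[Si](C)(C)C(C)(C)C)c(O[Si](C)(C)C(C)(C)C)c1)O2)CCCC(C)(C)O
F3 | step 5 | myrcenol (2-methyl-6-methylideneoct-7-en-2-ol) | C=CC(=C)CCCC(C)(C)O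
F4 | step 5 | (E)-allylboronate O-borate: 2-[(2E)-3,7-dimethyl-7-(pinacolatoboryloxy)oct-2-en-1-yl]-4,4,5,5-tetramethyl-1,3,2-dioxaborolane | CC(C)(CCC/C(C)=C/CB1OC(C)(C)C(C)(C)O1)OB1OC(C)(C)C(C)(C)O1
F5 | step 2 | 5,7-dihydroxy-6,8-diiodochromone | O=c1ccoc2c(I)c(O)c(I)c(O)c12
F6 | step 2 | 5,7-bis(tert-butyldimethylsilyloxy)-6,8-diiodochromone | O=c1ccoc2c(I)c(O[Si](C)(C)C(C)(C)C)c(I)c(O[Si](C)(C)C(C)(C)C)c12
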